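The disconnection reads the C1(=O)–C2=C3(–O–C10)–C4=C5 dienone as a ring-opened cyclobutene. The 3(2H)-furanone ring (O, C3, C2, C1, C10) bridges the ten-membered carbocycle C1–C10, with C2=C3 trans and C4=C5 Z in that ring; this is the cis,trans-diene that conrotatory opening of a cis-fused cyclobutene must give. Irradiating a trans-lactone-fused cyclooct-2-enone whose C10 oxygen carries an alkynyl (ynol) ether adds the alkyne across C2=C5 (forming C2–C3 and C4–C5). Thermal cleavage of C2–C5 then closes the furanone and enlarges the eight- to the ten-membered ring in the same flask. The precursor 29 already holds all stereocentres, the C8 ester and the C6/C12 lactone, but lacks C13.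

Key step: step 16

Remark: atoms keep the numbers they have in the target (the enone alkene of the cyclooctenone is therefore C2=C5). The alkynyl ether is built before any ester, lactone or enone exists because its formation needs KH and n-BuLi, and C15–OH is carried as a 4-methoxybenzyl ether so that fluoride alone removes the silyl groups.

Step 1
Reactants: 1 (S)-citramalic acid
Product: 2 2-[(4S)-2,2,4-trimethyl-5-oxo-1,3-dioxolan-4-yl]acetic acid
Conditions: Me2C(OMe)2, p-TsOH·H2O (cat.), 23 °C
Reagents that add atoms: 2,2-dimethoxypropane, COC(C)(C)OC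
Why: Acid-catalysed acetalisation of the α-hydroxy acid (dioxolanone formation) masks the tertiary C10 hydroxyl together with the C1 carboxyl and leaves only the C8 carboxyl free, without touching the stereocentre.

Step 2
Reactants: 2 2-[(4S)-2,2,4-trimethyl-5-oxo-1,3-dioxolan-4-yl]acetic acid
Product: 4 (3S)-3-hydroxy-3-methyloxolan-2-one, via hydroxy dioxolanone 3 (not isolated)
Conditions: BH3·SMe2, THF, 0 → 23 °C; MeOH; then p-TsOH (cat.), CH2Cl2, 23 °C
Reagents that add atoms: none
Why: Borane reduces the free carboxylic acid chemoselectively beside the ester-type dioxolanone carbonyl, and acid then drives translactonisation of the primary alcohol onto C1 with loss of acetone, which differentiates C1 (acyl) from C8 (alkoxy) and frees the tertiary alcohol.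

Step 3
Reactants: 4 (3S)-3-hydroxy-3-methyloxolan-2-one; 5 trichloroethylene
Product: 6 (3S)-3-{[(E)-1,2-dichloroethenyl]oxy}-3-methyloxolan-2-one
Conditions: KH (2 equiv), THF, 0 °C; Cl2C=CHCl, 0 → 23 °C
Reagents that add atoms: none
Why: Anti addition of the tertiary alkoxide to dichloroacetylene generated in the flask from trichloroethylene (the standard dichlorovinyl ether synthesis, known for tertiary alcohols) gives the (E)-ether; the lactone has no α-hydrogen, and no silyl ether is present that could migrate to the alkoxide.

Step 4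
Reactants: 6 (3S)-3-{[(E)-1,2-dichloroethenyl]oxy}-3-methyloxolan-2-one; 7 vinylmagnesium bromide
Product: 9 (3S)-3-{[(E)-1,2-dichloroethenyl]oxy}-3-methylhex-5-ene-1,4-diol (both epimers at the carbinol that is C1 of the target), via lactol 8 (not isolated)
Conditions: i-Bu2AlH, CH2Cl2, −78 °C; then CH2=CHMgBr, THF, −78 → 0 °C
Reagents that add atoms: none
Why: Partial reduction of the lactone to the lactol aluminate and Grignard addition to its open hydroxy-aldehyde form give the C1 allylic alcohol; the new C1 centre is not controlled and need not be, since step 13 oxidises it, and the dichlorovinyl ether is inert to both reagents at low temperature.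

Step 5
Reactants: 9 (3S)-3-{[(E)-1,2-dichloroethenyl]oxy}-3-methylhex-5-ene-1,4-diol
Product: 11 1-O-triethylsilyl-4-O-tert-butyldimethylsilyl ether of 9, via primary triethylsilyl ether 10 (not isolated)
Conditions: Et3SiCl (1.05 equiv), 2,6-lutidine, CH2Cl2, −78 → −20 °C; then t-BuMe2SiOTf, −78 → 0 °C
Reagents that add atoms: chlorotriethylsilane, CC[Si](Cl)(CC)CC; tert-butyldimethylsilyl trifluoromethanesulfonate, CC(C)(C)[Si](C)(C)OS(=O)(=O)C(F)(F)F
Why: Sequential silylation by steric differentiation puts the labile triethylsilyl group on the primary C8 hydroxyl and the robust tert-butyldimethylsilyl group on the hindered secondary C1 hydroxyl, so that C8 can later be unmasked first with fluoride.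

Step 6
Reactants: 11 bis-silyl dichlorovinyl ether; 12 formaldehyde (as paraformaldehyde)
Product: 15 C10-O-(3-hydroxyprop-1-ynyl) ether (propargylic alcohol) of the bis-silylated C1–C2/C8–C10 fragment, via chloroalkynyl ether 13 (not isolated), via lithium alkynyl ether 14 (not isolated)
Conditions: n-BuLi (2.4 equiv), THF, −78 → −40 °C; (CH2O)n, −78 → 0 °C; aq. NaHCO3
Reagents that add atoms: none
Why: Dehydrochlorination of the dichlorovinyl ether and chlorine–lithium exchange give the lithium alkoxyacetylide, which adds to formaldehyde (acetylide hydroxymethylation); the molecule holds only silyl ethers and an alkene here, the one point of the route at which n-BuLi can be used.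

Step 7
Reactants: 15 propargylic alcohol
Product: 16 15-O-(4-methoxybenzyl) ether of 15
Conditions: NaH, 4-MeOC6H4CH2Cl, Bu4NI (cat.), THF–DMF, 0 → 23 °C
Reagents that add atoms: 4-methoxybenzyl chloride, COc1ccc(CCl)cc1
Why: Williamson etherification of the propargylic alkoxide is safe because alkynyl ethers are base-stable, and the benzyl-type ether survives every later fluoride, Grignard, metathesis and enolate step until step 19.

Step 8
Reactants: 16 15-O-(4-methoxybenzyl) ether
Product: 17 primary C8 alcohol (1-O-desilylated 16)
Conditions: Bu4NF (1.05 equiv), THF, −20 °C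
Reagents that add atoms: none
Why: Fluoride cleaves the unhindered primary triethylsilyl ether much faster than the hindered secondary tert-butyldimethylsilyl ether (selective desilylation), under basic conditions that spare the acid-labile alkynyl ether.

Step 9
Reactants: 17 primary C8 alcohol
Product: 18 C8 aldehyde
Conditions: Dess–Martin periodinane, pyridine, CH2Cl2, 0 °C
Reagents that add atoms: none
Why: Dess–Martin oxidation buffered with pyridine gives the aldehyde without aqueous acid (hydration of the alkynyl ether) and without strong amine base (E1cB loss of the β-alkynyloxy group); 18 is used at once.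

Step 10
Reactants: 18 C8 aldehyde; 19 methyl 4-oxobutanoate
Product: 21 (7R,8R)-anti-aldol aldehyde as its 8-O-triethylsilyl ether (C6 aldehyde, C12 methyl ester), via aldol 20 (not isolated)
Conditions: D-proline (20 mol %), DMF, 4 °C, 19 (3 equiv) added over 24 h; then imidazole, Et3SiCl, 0 °C
Reagents that add atoms: chlorotriethylsilane, CC[Si](Cl)(CC)CC
Why: Proline-catalysed direct cross-aldol reaction of two aliphatic aldehydes: the enamine of the unhindered donor 19 adds to the β-branched acceptor 18 through the acid-organised chair transition state, which gives the anti aldol and sets C7 and C8 by catalyst control (D-proline gives 7R,8R, the mirror image of the sense known for L-proline), and silylation in the same flask blocks lactonisation of O8 onto C12 and retro-aldol cleavage.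

Step 11
Reactants: 21 silylated aldol aldehyde; 7 vinylmagnesium bromide
Product: 23 trans-4,5-disubstituted γ-butyrolactone (C6 vinyl, C7 bearing the C8–C10–C1 chain), via bromomagnesium alkoxide 22 (not isolated)
Conditions: CH2=CHMgBr, THF, −78 → 0 °C; aq. NH4Cl
Reagents that add atoms: none
Why: Felkin–Anh addition of the Grignard reagent to the α-branched aldehyde (the silyloxy-bearing C8 branch as the large group, reinforced by 1,3-anti induction from the β-silyloxy group) sets C6, and the alkoxide lactonises onto the methyl ester (5-exo-trig) to the trans lactone; aldehyde addition at −78 °C outruns attack on the ester.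

Step 12
Reactants: 23 bis-silylated lactone
Product: 24 C1,C8-diol lactone
Conditions: Bu4NF (3 equiv), THF, 0 → 23 °C
Reagents that add atoms: none
Why: Fluoride removes both silyl ethers (global desilylation) under basic conditions that leave the alkynyl ether, the 4-methoxybenzyl ether and the thermodynamically preferred trans γ-lactone intact.

Step 13
Reactants: 24 C1,C8-diol lactone
Product: 25 vinyl ketone (C1 ketone, free C8 alcohol)
Conditions: MnO2 (excess), CH2Cl2, 23 °C
Reagents that add atoms: none
Why: Manganese dioxide oxidises only the allylic C1 alcohol and leaves the saturated C8 alcohol (chemoselective allylic oxidation), which also removes the uncontrolled C1 centre.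

Step 14
Reactants: 25 vinyl ketone
Product: 26 (6R,7R,8R,10S)-lactone-fused (Z)-cyclooct-2-enone with free C8 alcohol
Conditions: second-generation Hoveyda–Grubbs catalyst (10 mol %), CH2Cl2 (2 mM), 40 °C
Reagents that add atoms: none
Why: Ring-closing metathesis: the ruthenium alkylidene forms at the C6 vinyl group and closes onto the vinyl ketone (only the Z alkene fits the eight-membered ring), helped by the trans-lactone and the C10 quaternary centre; the hindered internal alkynyl ether should react more slowly, and the 5-exo enyne mode is suppressed because the catalyst does not load onto the electron-poor vinyl ketone.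

Step 15
Reactants: 26 cyclooctenone alcohol; 27 (R)-2-methylbutanoic acid
Product: 29 (6R,7R,8R,10S)-lactone-fused (Z)-cyclooct-2-enone bearing the C8 (R)-2-methylbutanoate and the C10 O–C≡C–CH2O(4-methoxybenzyl) ether (the precursor), via mixed anhydride 28 (not isolated)
Conditions: 2,4,6-Cl3C6H2COCl, Et3N, THF, 23 °C; then 26, DMAP, PhMe, 23 °C
Reagents that add atoms: none
Why: Yamaguchi esterification acylates the hindered C8 alcohol through the mixed anhydride with retention at C8 and without racemising the α-centre of the acid; the acid is present only as its carboxylate, so it cannot add to the alkynyl ether.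

Step 16
Reactants: 29 lactone-fused cyclooctenone alkynyl ether
Product: 31 (6R,7R,8R,10S)-13-nor-15-O-(4-methoxybenzyl) furanone lactone (3(2H)-furanone bridging the ten-membered ring, C4=C5 Z), via cyclobutene 30 (not isolated)
Conditions: hν (366 nm), degassed CH2Cl2 (2 mM), 2,6-di-tert-butylpyridine (5 mol %), −40 °C; then dark, 23 °C
Reagents that add atoms: none
Why: Proposed new method: Excitation of the cyclooctenone (n→π*) and intersystem crossing give the enone triplet, whose α-carbon C2 bonds to the oxygen-bearing alkyne carbon C3 in a 5-exo-dig radical closure that forms the oxacycle O–C3–C2–C1–C10, and the resulting 1,4-diradical (C5 alkyl, C4 vinyl) couples after spin inversion to cyclobutene 30 with its enol-ether double bond C3=C4. On warming in the dark this strained donor–acceptor cyclobutene opens by 4π conrotation with cleavage of C2–C5, so that the five-membered ring becomes the 3(2H)-furanone and the ten-membered ring arises by two-carbon expansion of the eight-membered one and not by end-to-end closure. The closest known reaction types are the intramolecular enone–alkyne [2+2] photocycloaddition through a three-atom tether (straight adducts by 1,5-closure), the thermal opening of cis-bicyclo[6.2.0]dec-9-enes to cis,trans-cyclodeca-1,3-dienes, and the ring expansion of donor–acceptor cyclobutenes from Ficini cycloadditions; the ynol ether tether and the tandem are new. No stereocentre is created in 31 (C2 and C5 of 30, fixed by the tether and the cis fusion, become sp2), and the Z geometry of C4=C5 follows because the oxacycle forces C1 to rotate outward at C2, so that C6 must rotate inward at C5 of the cis-fused cyclobutene. The step needs straight regiochemistry, which the short C1–C10–O tether secures, and cis ring fusion, which the trans-fused lactone and the C10 quaternary centre favour by stiffening the ring against twisting to a trans-cyclooctenone, while long-wavelength light, low temperature and high dilution limit that pathway and secondary photoreactions. Traces of acid and temperatures above ambient are excluded because the tertiary alkynyl ether hydrates and undergoes retro-ene cleavage.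

Step 17
Reactants: 31 13-nor furanone lactone; 32 N,N-dimethylmethyleneiminium iodide
Product: 34 11-(dimethylaminomethyl) lactone (Mannich base, C11 epimers), via lithium enolate 33 (not isolated)
Conditions: LiN(SiMe3)2 (1.1 equiv), THF, −78 °C; CH2=NMe2+ iodide, −78 → 0 °C
Reagents that add atoms: none
Why: Kinetic deprotonation of the lactone α-methylene C11 (the most accessible acidic C–H, since the ketone has no α-hydrogen and the ester α-hydrogen is tertiary and hindered) and Mannich reaction of the enolate with the iminium salt install C13; the C11 configuration is irrelevant.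

Step 18
Reactants: 34 Mannich base
Product: 36 15-O-(4-methoxybenzyl) ether of the target (α-methylene lactone), via ammonium iodide 35 (not isolated)
Conditions: MeI, CH2Cl2–MeOH, 23 °C; then aq. NaHCO3
Reagents that add atoms: none
Why: N-Methylation and base-induced β-elimination of trimethylamine from the β-ammonio lactone (E1cB, Hofmann-type) give the exocyclic C11=C13 alkene.

Step 19
Reactants: 36 15-O-(4-methoxybenzyl) ether of the target
Product: 37 target CNP0307052.2
Conditions: DDQ, CH2Cl2–pH 7 buffer, 0 °C
Reagents that add atoms: none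
Why: Oxidative cleavage of the 4-methoxybenzyl ether by DDQ (benzylic hydride abstraction, then hydrolysis of the oxocarbenium ion) frees the C15 alcohol under neutral conditions that spare the dienone, the ester and the α-methylene lactone.

Compound list

1 | (S)-citramalic acid | OC(=O)[C@](C)(CC(=O)O)O | starting material
2 | 2-[(4S)-2,2,4-trimethyl-5-oxo-1,3-dioxolan-4-yl]acetic acid | CC1(C)OC(=O)[C@](C)(CC(=O)O)O1 | intermediate
3 | (5S)-5-(2-hydroxyethyl)-2,2,5-trimethyl-1,3-dioxolan-4-one | CC1(C)OC(=O)[C@](C)(CCO)O1 | intermediate (not isolated)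
4 | (3S)-3-hydroxy-3-methyloxolan-2-one | O=C1[C@](C)(CCO1)O | intermediate
5 | trichloroethylene | ClC=C(Cl)Cl | starting material
6 | (3S)-3-{[(E)-1,2-dichloroethenyl]oxy}-3-methyloxolan-2-one | O=C1[C@](C)(CCO1)O/C(Cl)=C\Cl | intermediate
7 | vinylmagnesium bromide | C=C[Mg]Br | starting material
8 | (3S)-3-{[(E)-1,2-dichloroethenyl]oxy}-3-methyloxolan-2-ol (lactol, formed as its aluminium alkoxide) | OC1[C@](C)(CCO1)O/C(Cl)=C\Cl | intermediate (not isolated)
9 | (3S)-3-{[(E)-1,2-dichloroethenyl]oxy}-3-methylhex-5-ene-1,4-diol (C1 epimers, target numbering) | C=CC(O)[C@](C)(CCO)O/C(Cl)=C\Cl | intermediate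
10 | 1-O-triethylsilyl ether of 9 | C=CC(O)[C@](C)(CCO[Si](CC)(CC)CC)O/C(Cl)=C\Cl | intermediate (not isolated)
11 | 1-O-triethylsilyl-4-O-tert-butyldimethylsilyl ether of 9 | C=CC(O[Si](C)(C)C(C)(C)C)[C@](C)(CCO[Si](CC)(CC)CC)O/C(Cl)=C\Cl | intermediate
12 | formaldehyde (as paraformaldehyde) | C=O | starting material
13 | C10-O-chloroethynyl ether of the bis-silylated fragment | C=CC(O[Si](C)(C)C(C)(C)C)[C@](C)(CCO[Si](CC)(CC)CC)OC#CCl | intermediate (not isolated)
14 | C10-O-lithioethynyl ether of the bis-silylated fragment | C=CC(O[Si](C)(C)C(C)(C)C)[C@](C)(CCO[Si](CC)(CC)CC)OC#C[Li] | intermediate (not isolated)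
15 | C10-O-(3-hydroxyprop-1-ynyl) ether (C15 alcohol) of the bis-silylated fragment, C10 (S) | C=CC(O[Si](C)(C)C(C)(C)C)[C@](C)(CCO[Si](CC)(CC)CC)OC#CCO | intermediate
16 | 15-O-(4-methoxybenzyl) ether of 15 | C=CC(O[Si](C)(C)C(C)(C)C)[C@](C)(CCO[Si](CC)(CC)CC)OC#CCOCc1ccc(OC)cc1 | intermediate
17 | primary C8 alcohol (C1-O-TBS, C10 alkynyl ether) | C=CC(O[Si](C)(C)C(C)(C)C)[C@](C)(CCO)OC#CCOCc1ccc(OC)cc1 | intermediate
18 | C8 aldehyde | C=CC(O[Si](C)(C)C(C)(C)C)[C@](C)(CC=O)OC#CCOCc1ccc(OC)cc1 | intermediate
19 | methyl 4-oxobutanoate | COC(=O)CCC=O | starting material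
20 | (7R,8R)-anti-aldol (C6 aldehyde, C8 alcohol, C12 methyl ester) | C=CC(O[Si](C)(C)C(C)(C)C)[C@](C)(C[C@@H](O)[C@H](C=O)CC(=O)OC)OC#CCOCc1ccc(OC)cc1 | intermediate (not isolated)
21 | 8-O-triethylsilyl ether of 20 | C=CC(O[Si](C)(C)C(C)(C)C)[C@](C)(C[C@@H](O[Si](CC)(CC)CC)[C@H](C=O)CC(=O)OC)OC#CCOCc1ccc(OC)cc1 | intermediate
22 | bromomagnesium alkoxide of the C6 vinyl carbinol (C6, C7, C8 arranged as in 37) | C=CC(O[Si](C)(C)C(C)(C)C)[C@](C)(C[C@@H](O[Si](CC)(CC)CC)[C@H]([C@H](O[Mg]Br)C=C)CC(=O)OC)OC#CCOCc1ccc(OC)cc1 | intermediate (not isolated)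
23 | trans-γ-lactone (C6 vinyl; C8-O-TES, C1-O-TBS; C6, C7, C8, C10 arranged as in 37) | C=CC(O[Si](C)(C)C(C)(C)C)[C@](C)(C[C@@H](O[Si](CC)(CC)CC)[C@H]1CC(=O)O[C@@H]1C=C)OC#CCOCc2ccc(OC)cc2 | intermediate
24 | C1,C8-diol lactone (C1 epimers) | C=CC(O)[C@](C)(C[C@@H](O)[C@H]1CC(=O)O[C@@H]1C=C)OC#CCOCc2ccc(OC)cc2 | intermediate
25 | vinyl ketone (C1 ketone, C8 alcohol, C6 vinyl lactone) | C=CC(=O)[C@](C)(C[C@@H](O)[C@H]1CC(=O)O[C@@H]1C=C)OC#CCOCc2ccc(OC)cc2 | intermediate
26 | (6R,7R,8R,10S)-lactone-fused (Z)-cyclooct-2-enone, C8 alcohol | C1C(=O)O[C@@H]2/C=C\C(=O)[C@](C)(C[C@@H](O)[C@@H]12)OC#CCOCc3ccc(OC)cc3 | intermediate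
27 | (R)-2-methylbutanoic acid | OC(=O)[C@H](C)CC | starting material
28 | (R)-2-methylbutanoic 2,4,6-trichlorobenzoic anhydride | Clc1cc(Cl)cc(Cl)c1C(=O)OC(=O)[C@H](C)CC | intermediate (not isolated)
29 | (6R,7R,8R,10S)-lactone-fused (Z)-cyclooct-2-enone, C8 (R)-2-methylbutanoate, C10 O–C≡C–CH2O(4-methoxybenzyl) ether (precursor) | C1C(=O)O[C@@H]2/C=C\C(=O)[C@](C)(C[C@@H](OC(=O)[C@H](C)CC)[C@@H]12)OC#CCOCc3ccc(OC)cc3 | intermediate
30 | cis-fused cyclobutene photoadduct (C2–C3 and C4–C5 formed, C3=C4 enol ether) | C1C(=O)O[C@@H]2[C@H]3C(COCc4ccc(OC)cc4)=C5[C@H]3C(=O)[C@@](C)(O5)C[C@@H](OC(=O)[C@H](C)CC)[C@@H]12 | intermediate (not isolated)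
31 | (6R,7R,8R,10S)-13-nor-15-O-(4-methoxybenzyl) furanone lactone (C4=C5 Z) | C1C(=O)O[C@@H]2/C=C(/COCc3ccc(OC)cc3)C3=CC(=O)[C@](C)(C[C@@H](OC(=O)[C@H](C)CC)[C@@H]12)O3 | intermediate
32 | N,N-dimethylmethyleneiminium iodide | C=[N+](C)C.[I-] | starting material
33 | lithium enolate of lactone 31 | C1=C(O[Li])O[C@@H]2/C=C(/COCc3ccc(OC)cc3)C3=CC(=O)[C@](C)(C[C@@H](OC(=O)[C@H](C)CC)[C@@H]12)O3 | intermediate (not isolated)
34 | 11-(dimethylaminomethyl) lactone (C11 epimers) | CN(C)CC1C(=O)O[C@@H]2/C=C(/COCc3ccc(OC)cc3)C3=CC(=O)[C@](C)(C[C@@H](OC(=O)[C@H](C)CC)[C@@H]12)O3 | intermediate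
35 | 11-(trimethylammoniomethyl) lactone iodide | C[N+](C)(C)CC1C(=O)O[C@@H]2/C=C(/COCc3ccc(OC)cc3)C3=CC(=O)[C@](C)(C[C@@H](OC(=O)[C@H](C)CC)[C@@H]12)O3.[I-] | intermediate (not isolated)
36 | 15-O-(4-methoxybenzyl) ether of the target | C=C1C(=O)O[C@@H]2/C=C(/COCc3ccc(OC)cc3)C3=CC(=O)[C@](C)(C[C@@H](OC(=O)[C@H](C)CC)[C@@H]12)O3 | intermediate
37 | CNP0307052.2 (6R,7R,8R,10S; ester R) | C=C1C(=O)O[C@@H]2/C=C(/CO)C3=CC(=O)[C@](C)(C[C@@H](OC(=O)[C@H](C)CC)[C@@H]12)O3 | target

Total step count: 19. Longest linear sequence: 19 steps from 1 (all other building blocks are commercial).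

Steps most likely to fail

Step 16 (proposed new method). What may go wrong: photoisomerisation of the cyclooctenone to its trans isomer, which would lead to trans-fused or intermolecular adducts and hence the wrong C4=C5 geometry; retro-ene loss of the tertiary alkynyl ether; secondary photoreaction of the cyclobutene before it opens. The fallback uses known reaction types only, sets out from diol 24 and returns at 31. Ring-closing enyne metathesis of 24 (second-generation Grubbs catalyst, CH2Cl2, ethylene atmosphere, 40 °C) would join the C1 vinyl group to the alkynyl ether in the 5-exo mode and should give the dienyl dihydrofuranol F1. MnO2 oxidation of its allylic alcohol should give the 3(2H)-furanone F2, and Yamaguchi esterification with 27 should give the ester F3. Ring-closing metathesis of the 1,1-disubstituted alkene on C4 with the C6 vinyl group (second-generation Hoveyda–Grubbs catalyst, toluene, 80 °C, high dilution) would then close the ten-membered ring at C4=C5 and deliver 31; the Z isomer would have to be separated if the E isomer also forms. Furanone and ten-membered ring are then made by two metatheses and no light is needed.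

Step 10. What may go wrong: the secondary amine also forms the enamine of acceptor 18, from which the tertiary alkynyloxy group can be lost by β-elimination, and self-aldol of 19 competes, so conversion to the anti aldol stays low. The fallback is amine-free lithium enolate chemistry; it sets out from 18 and returns at 23. Addition of 18 at −100 °C to the doubly deprotonated (S)-2-hydroxy-1,2,2-triphenylethyl acetate (LDA, THF, then MgBr2) should give the β-hydroxy ester F4, with C8 set by the auxiliary. K2CO3 in MeOH should give the methyl ester F5. Dianion alkylation (LDA, 2.2 equiv, then tert-butyl bromoacetate; Fráter–Seebach, anti) should give the diester F6, and Et3SiCl with imidazole the silyl ether F7. i-Bu2AlH at −78 °C should reduce the methyl ester to the aldehyde F8. CH2=CHMgBr, then warming with a little KOt-Bu, should give 23 by lactonisation with loss of tert-butanol.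

Step 14. What may go wrong: the ruthenium alkylidene engages the alkynyl ether (enyne metathesis) instead of closing the eight-membered enone, or the closure is too slow at a temperature the alkynyl ether tolerates. The fallback protects the alkyne during metathesis; it sets out from 25 and returns at 26. Co2(CO)8 in CH2Cl2 at 23 °C should give the Co2(CO)6 complex of the alkynyl ether F9. Ring-closing metathesis under the conditions of step 14 should give the complexed cyclooctenone F10. Mild decomplexation (Bu4NF, THF, −10 °C, or Me3NO) should release 26.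

Further compounds

F1 | step 16 | dienyl 4-hydroxy-4,5-dihydrofuran from enyne metathesis of 24 (C2=C3 in the oxacycle, C4 bearing =CH2 and CH2O(4-methoxybenzyl)) | C=C(COCc1ccc(OC)cc1)C1=CC(O)[C@](C)(C[C@@H](O)[C@H]2CC(=O)O[C@@H]2C=C)O1
F2 | step 16 | 3(2H)-furanone with free C8 alcohol | C=C(COCc1ccc(OC)cc1)C1=CC(=O)[C@](C)(C[C@@H](O)[C@H]2CC(=O)O[C@@H]2C=C)O1
F3 | step 16 | 3(2H)-furanone C8 (R)-2-methylbutanoate (diene for ring closure at C4=C5) | C=C(COCc1ccc(OC)cc1)C1=CC(=O)[C@](C)(C[C@@H](OC(=O)[C@H](C)CC)[C@H]2CC(=O)O[C@@H]2C=C)O1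
F4 | step 10 | (S)-2-hydroxy-1,2,2-triphenylethyl ester of the C8 β-hydroxy acid (acetate aldol of 18) | C=CC(O[Si](C)(C)C(C)(C)C)[C@](C)(C[C@@H](O)CC(=O)O[C@@H](c1ccccc1)C(O)(c1ccccc1)c1ccccc1)OC#CCOCc1ccc(OC)cc1
F5 | step 10 | methyl β-hydroxy ester (C8 alcohol, C6 ester) | C=CC(O[Si](C)(C)C(C)(C)C)[C@](C)(C[C@@H](O)CC(=O)OC)OC#CCOCc1ccc(OC)cc1
F6 | step 10 | anti-alkylated diester (C6 methyl ester, C12 tert-butyl ester, C8 alcohol) | C=CC(O[Si](C)(C)C(C)(C)C)[C@](C)(C[C@@H](O)[C@H](C(=O)OC)CC(=O)OC(C)(C)C)OC#CCOCc1ccc(OC)cc1
F7 | step 10 | 8-O-triethylsilyl ether of F6 | C=CC(O[Si](C)(C)C(C)(C)C)[C@](C)(C[C@@H](O[Si](CC)(CC)CC)[C@H](C(=O)OC)CC(=O)OC(C)(C)C)OC#CCOCc1ccc(OC)cc1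
F8 | step 10 | C6 aldehyde with C12 tert-butyl ester | C=CC(O[Si](C)(C)C(C)(C)C)[C@](C)(C[C@@H](O[Si](CC)(CC)CC)[C@H](C=O)CC(=O)OC(C)(C)C)OC#CCOCc1ccc(OC)cc1
F9 | step 14 | Co2(CO)6 complex of the alkynyl ether of 25 | C=CC(=O)[C@](C)(C[C@@H](O)[C@H]1CC(=O)O[C@@H]1C=C)OC12C3(COCc4ccc(OC)cc4)[Co]1(=C=O)(=C=O)(=C=O)[Co]23(=C=O)(=C=O)=C=O
F10 | step 14 | Co2(CO)6 complex of the alkynyl ether of 26 | C1C(=O)O[C@@H]2/C=C\C(=O)[C@](C)(C[C@@H](O)[C@@H]12)OC12C3(COCc4ccc(OC)cc4)[Co]1(=C=O)(=C=O)(=C=O)[Co]23(=C=O)(=C=O)=C=O
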